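The benzene ring is taken apart into three alkynes. The O1–C2–C3 chain of the dihydrofuran serves as a three-atom tether between an ethynyl ether (C7a≡C7) and an internal alkyne (C3a≡C4) that carries the Z-styryl group. A third alkyne (C5≡C6) brings the prenyl group and a boronate as the future C6 hydroxyl. One rhodium-catalysed cyclotrimerisation forms C3a–C7a, C4–C5 and C6–C7 and closes the oxygen ring and the arene together, so the arene is born fully substituted and C4, meta to both oxygens, never needs substitution. The precursor is an (S)-configured ethynyl ether enediyne whose stereocentre comes from a glycerate ester.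

Key step: step 10

Remark on the chemistry: the tertiary hydroxyl is carried as a tetrahydropyranyl acetal and not as a silyl ether, because a silyl group could migrate between the two vicinal oxygens once the secondary potassium alkoxide of step 7 is formed; the acetal carbon is an uncontrolled mixture of epimers, is left undefined in the SMILES, and is lost in step 12.

Step 1
Reactants: 1 methyl (4S)-2,2-dimethyl-1,3-dioxolane-4-carboxylate
Product: 2 2-[(4S)-2,2-dimethyl-1,3-dioxolan-4-yl]propan-2-ol
Conditions: MeMgBr (3 equiv), THF, 0 °C to rt; aq. NH4Cl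
Reagents that add atoms: methylmagnesium bromide, C[Mg]Br
Why: Double Grignard addition to the ester should give the tertiary carbinol, addition to the intermediate ketone being faster than its enolisation, so the existing (S) centre is kept.

Step 2
Reactants: 2 2-[(4S)-2,2-dimethyl-1,3-dioxolan-4-yl]propan-2-ol
Product: 3 (2S)-3-methylbutane-1,2,3-triol
Conditions: Dowex 50WX8 (H+ form), MeOH–H2O (9:1), 40 °C; filter, evaporate
Reagents that add atoms: none
Why: Acid-catalysed acetal hydrolysis frees the 1,2-diol without touching any bond at the stereocentre, and the resin allows isolation of the water-soluble triol without extraction.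

Step 3
Reactants: 3 (2S)-3-methylbutane-1,2,3-triol
Product: 5 2-[(2S)-oxiran-2-yl]propan-2-ol, via primary monotosylate 4 (not isolated)
Conditions: TsCl (1.05 equiv), Bu2SnO (2 mol%), Et3N (1.2 equiv), CH2Cl2–MeCN, 0 °C to rt; then K2CO3 (2 equiv), MeOH, 0 °C, 1 h; careful concentration, bulb-to-bulb distillation
Reagents that add atoms: 4-methylbenzenesulfonyl chloride, Cc1ccc(cc1)S(=O)(=O)Cl (its atoms stay only in 4)
Why: Tin-acetal-catalysed sulfonylation should select the primary hydroxyl of the 1,2-diol and the secondary alkoxide then displaces the tosylate in a 3-exo-tet Williamson closure that leaves the C–O bond of the stereocentre intact, so (S) is retained.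

Step 4
Reactants: 5 2-[(2S)-oxiran-2-yl]propan-2-ol
Product: 6 2-({2-[(2S)-oxiran-2-yl]propan-2-yl}oxy)oxane (both epimers at the acetal carbon)
Conditions: 3,4-dihydro-2H-pyran (1.5 equiv), PPTS (5 mol%), CH2Cl2, rt
Reagents that add atoms: 3,4-dihydro-2H-pyran, C1CCOC=C1
Why: Acid-catalysed addition of the tertiary alcohol to the enol ether (tetrahydropyranylation) should proceed under a catalyst too weak to open the epoxide.

Step 5
Reactants: 6 2-({2-[(2S)-oxiran-2-yl]propan-2-yl}oxy)oxane
Product: 7 (3S)-2-methyl-2-(oxan-2-yloxy)hex-5-yn-3-ol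
Conditions: lithium acetylide–ethylenediamine complex (2.5 equiv), DMSO–THF, 0 °C to rt; H2O
Reagents that add atoms: lithium acetylide–ethylenediamine complex, [Li]C#C.NCCN
Why: SN2 opening of the terminal epoxide by the acetylide at the unhindered CH2 releases the secondary alcohol while the C–O bond at the stereocentre is not broken, so (S) is retained.

Step 6
Reactants: 7 (3S)-2-methyl-2-(oxan-2-yloxy)hex-5-yn-3-ol; 8 (Z)-(2-bromoethenyl)benzene
Product: 9 (3S,7Z)-2-methyl-2-(oxan-2-yloxy)-8-phenyloct-7-en-5-yn-3-ol
Conditions: Pd(PPh3)2Cl2 (2 mol%), CuI (4 mol%), Et3N, THF, rt, Ar, dark; 8 (1.2 equiv)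
Reagents that add atoms: none
Why: Sonogashira coupling of the terminal alkyne with the vinyl bromide should retain the Z geometry, since oxidative addition and reductive elimination at the sp2 carbon are stereoretentive.

Step 7
Reactants: 9 (3S,7Z)-2-methyl-2-(oxan-2-yloxy)-8-phenyloct-7-en-5-yn-3-ol; 10 trichloroethene
Product: 13 2-{[(3S,7Z)-3-(ethynyloxy)-2-methyl-8-phenyloct-7-en-5-yn-2-yl]oxy}oxane, via dichlorovinyl ether 11 (not isolated), via lithium alkynyl ether 12 (not isolated)
Conditions: KH (1.3 equiv), THF, 0 °C to rt; 10 (1.1 equiv), −50 °C to rt; then n-BuLi (2.6 equiv), −78 to −40 °C; MeOH, −78 °C; rapid filtration through Et3N-deactivated silica, product used at once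
Reagents that add atoms: n-butyllithium, [Li]CCCC (lithium only in 12)
Why: In the one-pot trichloroethene route to alkynyl ethers the potassium alkoxide should add anti to dichloroacetylene formed in situ to give the E-dichlorovinyl ether, and butyllithium then effects dehydrochlorination and chlorine–lithium exchange to the lithium alkynyl ether, which is protonated; the O–C bond of the stereocentre is never broken and the acetal cannot migrate.

Step 8
Reactants: 14 1-bromo-3-methylbut-2-ene
Product: 15 5-methylhex-4-en-1-yne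
Conditions: HC≡CMgBr (1.5 equiv, 0.5 M in THF), CuBr·SMe2 (5 mol%), THF, 0 °C to rt; fractional distillation
Reagents that add atoms: ethynylmagnesium bromide, C#C[Mg]Br
Why: Copper-catalysed coupling of an alkynyl Grignard reagent with an allylic bromide should take place at the unhindered primary carbon (SN2) and give the skipped enyne.

Step 9
Reactants: 15 5-methylhex-4-en-1-yne
Product: 18 4,4,5,5-tetramethyl-2-(5-methylhex-4-en-1-yn-1-yl)-1,3,2-dioxaborolane, via lithium acetylide 16 (not isolated), via lithium alkynylborate 17 (not isolated)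
Conditions: n-BuLi (1.0 equiv), Et2O, −78 °C; 2-isopropoxy-4,4,5,5-tetramethyl-1,3,2-dioxaborolane (1.0 equiv), −78 °C, 2 h; HCl in Et2O (1.05 equiv), −78 °C to rt; filter, distil
Reagents that add atoms: 2-isopropoxy-4,4,5,5-tetramethyl-1,3,2-dioxaborolane, CC(C)OB1OC(C)(C)C(C)(C)O1; n-butyllithium, [Li]CCCC (lithium only in 16 and 17)
Why: Alkynylboronate synthesis from a lithium acetylide: the terminal C–H is removed selectively at −78 °C, the acetylide forms an ate complex with the alkoxyborane, and anhydrous acid expels isopropoxide.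

Step 10
Reactants: 13 2-{[(3S,7Z)-3-(ethynyloxy)-2-methyl-8-phenyloct-7-en-5-yn-2-yl]oxy}oxane; 18 4,4,5,5-tetramethyl-2-(5-methylhex-4-en-1-yn-1-yl)-1,3,2-dioxaborolane
Product: 19 2-[(2S)-5-(3-methylbut-2-en-1-yl)-2-[2-(oxan-2-yloxy)propan-2-yl]-4-[(Z)-2-phenylethenyl]-2,3-dihydro-1-benzofuran-6-yl]-4,4,5,5-tetramethyl-1,3,2-dioxaborolane
Conditions: [Rh(cod)2]BF4 (5 mol%), rac-BINAP (5 mol%), H2 (1 atm, 30 min) then Ar, CH2Cl2, 4 Å MS, rt; 18 (3 equiv); 13 added over 6 h by syringe pump; dark
Reagents that add atoms: none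
Why: The cationic monovalent rhodium–bisphosphine fragment should bind the two tethered alkynes of 13 and couple them oxidatively to a trivalent rhodacyclopentadiene, which forms C3a–C7a; 18 then inserts into a Rh–C bond and reductive elimination forms C4–C5 and C6–C7 and releases arene and catalyst. The closest known reactions are the rhodium- and ruthenium-catalysed [2+2+2] cycloadditions of 1,6-diynes with alkynylboronates and the room-temperature rhodium-catalysed cyclotrimerisations of ethynyl ethers. The dihydrofuran ring closes in the oxidative cyclisation, where the O1–C2–C3 tether holds C7a and C3a together in a bicyclic metallacycle, and the benzene ring closes by insertion and reductive elimination. No stereocentre is formed and C2 is not involved, so its (S) configuration and the Z alkene are carried through unchanged. The step needs control of the orientation of 18, which rests on sterics: the pinacolboryl end should avoid the styryl-bearing C4 and bond to the unsubstituted C7, leaving the slim CH2 end next to C4. Cross-reaction over self-trimerisation of the terminal ynol ether is favoured by slow addition of 13 to excess 18, and room temperature in the dark protects the ethynyl ether from thermal loss of alkene and the Z alkene from isomerisation.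

Step 11
Reactants: 19 2-[(2S)-5-(3-methylbut-2-en-1-yl)-2-[2-(oxan-2-yloxy)propan-2-yl]-4-[(Z)-2-phenylethenyl]-2,3-dihydro-1-benzofuran-6-yl]-4,4,5,5-tetramethyl-1,3,2-dioxaborolane
Product: 20 (2S)-5-(3-methylbut-2-en-1-yl)-2-[2-(oxan-2-yloxy)propan-2-yl]-4-[(Z)-2-phenylethenyl]-2,3-dihydro-1-benzofuran-6-ol
Conditions: NaBO3·4H2O (3 equiv), THF–H2O (1:1), rt, dark
Reagents that add atoms: sodium perborate tetrahydrate, [Na+].[O-]OB=O.O.O.O.O
Why: Ipso-oxidation of the arylboronate (peroxide adds to boron, the aryl group shifts from boron to oxygen, hydrolysis frees the phenol) is mild and weakly basic, so the alkenes and the acetal should survive.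

Step 12
Reactants: 20 (2S)-5-(3-methylbut-2-en-1-yl)-2-[2-(oxan-2-yloxy)propan-2-yl]-4-[(Z)-2-phenylethenyl]-2,3-dihydro-1-benzofuran-6-ol
Product: 21 (2S)-2-(2-hydroxypropan-2-yl)-5-(3-methylbut-2-en-1-yl)-4-[(Z)-2-phenylethenyl]-2,3-dihydro-1-benzofuran-6-ol
Conditions: PPTS (0.2 equiv), MeOH, rt to 35 °C, dark
Reagents that add atoms: none
Why: Acid-catalysed acetal exchange with methanol removes the tetrahydropyranyl group under a catalyst too weak to protonate the prenyl alkene, so neither chroman formation nor Z to E isomerisation is expected.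

Compound list
1 | methyl (4S)-2,2-dimethyl-1,3-dioxolane-4-carboxylate | COC(=O)[C@@H]1COC(C)(C)O1 | starting material
2 | 2-[(4S)-2,2-dimethyl-1,3-dioxolan-4-yl]propan-2-ol | CC(C)(O)[C@@H]1COC(C)(C)O1 | intermediate
3 | (2S)-3-methylbutane-1,2,3-triol | CC(C)(O)[C@@H](O)CO | intermediate
4 | (2S)-2,3-dihydroxy-3-methylbutyl 4-methylbenzenesulfonate | CC(C)(O)[C@@H](O)COS(=O)(=O)c1ccc(C)cc1 | intermediate (not isolated)
5 | 2-[(2S)-oxiran-2-yl]propan-2-ol | CC(C)(O)[C@@H]1CO1 | intermediate
6 | 2-({2-[(2S)-oxiran-2-yl]propan-2-yl}oxy)oxane, both epimers at the acetal carbon | CC(C)(OC1CCCCO1)[C@@H]1CO1 | intermediate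
7 | (3S)-2-methyl-2-(oxan-2-yloxy)hex-5-yn-3-ol, both acetal epimers | CC(C)(OC1CCCCO1)[C@@H](O)CC#C | intermediate
8 | (Z)-(2-bromoethenyl)benzene | Br/C=C\c1ccccc1 | starting material
9 | (3S,7Z)-2-methyl-2-(oxan-2-yloxy)-8-phenyloct-7-en-5-yn-3-ol, both acetal epimers | CC(C)(OC1CCCCO1)[C@@H](O)CC#C/C=C\c1ccccc1 | intermediate
10 | trichloroethene | ClC=C(Cl)Cl | starting material
11 | 2-({(3S,7Z)-3-{[(E)-1,2-dichloroethenyl]oxy}-2-methyl-8-phenyloct-7-en-5-yn-2-yl}oxy)oxane, both acetal epimers | CC(C)(OC1CCCCO1)[C@@H](O/C(Cl)=C\Cl)CC#C/C=C\c1ccccc1 | intermediate (not isolated)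
12 | lithium 2-{[(3S,7Z)-2-methyl-2-(oxan-2-yloxy)-8-phenyloct-7-en-5-yn-3-yl]oxy}ethynide, both acetal epimers | CC(C)(OC1CCCCO1)[C@@H](OC#C[Li])CC#C/C=C\c1ccccc1 | intermediate (not isolated)
13 | 2-{[(3S,7Z)-3-(ethynyloxy)-2-methyl-8-phenyloct-7-en-5-yn-2-yl]oxy}oxane, both acetal epimers | CC(C)(OC1CCCCO1)[C@@H](OC#C)CC#C/C=C\c1ccccc1 | intermediate (key-step precursor)
14 | 1-bromo-3-methylbut-2-ene | CC(C)=CCBr | starting material
15 | 5-methylhex-4-en-1-yne | CC(C)=CCC#C | intermediate
16 | (5-methylhex-4-en-1-yn-1-yl)lithium | CC(C)=CCC#C[Li] | intermediate (not isolated)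
17 | lithium 4,4,5,5-tetramethyl-2-(5-methylhex-4-en-1-yn-1-yl)-2-(propan-2-yloxy)-1,3,2-dioxaborolan-2-uide | CC(C)=CCC#C[B-]1(OC(C)C)OC(C)(C)C(C)(C)O1.[Li+] | intermediate (not isolated)
18 | 4,4,5,5-tetramethyl-2-(5-methylhex-4-en-1-yn-1-yl)-1,3,2-dioxaborolane | CC(C)=CCC#CB1OC(C)(C)C(C)(C)O1 | intermediate
19 | 2-[(2S)-5-(3-methylbut-2-en-1-yl)-2-[2-(oxan-2-yloxy)propan-2-yl]-4-[(Z)-2-phenylethenyl]-2,3-dihydro-1-benzofuran-6-yl]-4,4,5,5-tetramethyl-1,3,2-dioxaborolane, both acetal epimers | CC(C)=CCc1c(B3OC(C)(C)C(C)(C)O3)cc2c(c1/C=C\c1ccccc1)C[C@@H](C(C)(C)OC1CCCCO1)O2 | intermediate (key-step product)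
20 | (2S)-5-(3-methylbut-2-en-1-yl)-2-[2-(oxan-2-yloxy)propan-2-yl]-4-[(Z)-2-phenylethenyl]-2,3-dihydro-1-benzofuran-6-ol, both acetal epimers | CC(C)=CCc1c(O)cc2c(c1/C=C\c1ccccc1)C[C@@H](C(C)(C)OC1CCCCO1)O2 | intermediate
21 | (2S)-2-(2-hydroxypropan-2-yl)-5-(3-methylbut-2-en-1-yl)-4-[(Z)-2-phenylethenyl]-2,3-dihydro-1-benzofuran-6-ol | CC(C)=CCc1c(O)cc2c(c1/C=C\c1ccccc1)C[C@@H](C(C)(C)O)O2 | target

Total step count: 12 (steps 1–7 and 10–12 on the main line, steps 8 and 9 for the alkynylboronate).
Longest linear sequence: 10 steps (1–7, 10, 11, 12).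

Steps most likely to fail

Step 10. The unsymmetrical boronate alkyne may insert into the rhodacycle with mixed or reversed orientation, because the electron-poor carbon next to tricoordinate boron can compete with the steric preference; in addition the terminal ynol ether may oligomerise before it is intercepted. The fallback changes the boron partner to one that steers by size alone and changes the order of unmasking. It sets out from enyne 15: zinc-catalysed dehydrogenative borylation with 1,8-naphthalenediaminatoborane (Zn(OTf)2, pyridine, EtCN, 100 °C) should give the alkynyl boramide 2-(5-methylhex-4-en-1-yn-1-yl)-2,3-dihydro-1H-naphtho[1,8-de][1,3,2]diazaborinine F1, in which the nitrogen lone pairs fill the boron p orbital and the flat diaminonaphthalene plate adds bulk. Rhodium-catalysed cyclotrimerisation of F1 with diyne 13 under the conditions of step 10 (alkynyl boramides are established partners in this reaction type) should give the aryl boramide 2-[(2S)-5-(3-methylbut-2-en-1-yl)-2-[2-(oxan-2-yloxy)propan-2-yl]-4-[(Z)-2-phenylethenyl]-2,3-dihydro-1-benzofuran-6-yl]-2,3-dihydro-1H-naphtho[1,8-de][1,3,2]diazaborinine F2. Aqueous acid (2 M H2SO4, THF, rt) would remove the diaminonaphthalene and the tetrahydropyranyl group together to give [(2S)-2-(2-hydroxypropan-2-yl)-5-(3-methylbut-2-en-1-yl)-4-[(Z)-2-phenylethenyl]-2,3-dihydro-1-benzofuran-6-yl]boronic acid F3, and perborate oxidation of F3 (as in step 11) comes back to the route at target 21.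

Step 7. The hindered secondary alkoxide may capture dichloroacetylene slowly or unselectively, and the strongly basic medium may attack the enyne (propargylic deprotonation with loss of the β-alkoxy group, or addition of butyllithium). The fallback builds the ynol ether carbons from a formate and never generates the free alkoxide or dichloroacetylene. It sets out from alcohol 9: formylation (acetic formic anhydride, pyridine, 0 °C) gives (3S,7Z)-2-methyl-2-(oxan-2-yloxy)-8-phenyloct-7-en-5-yn-3-yl formate F4; Wittig-type dichloromethylenation of the formate carbonyl (PPh3, CCl4, THF, 60 °C, the first half of a Corey–Fuchs-type sequence) gives 2-({(3S,7Z)-3-[(2,2-dichloroethenyl)oxy]-2-methyl-8-phenyloct-7-en-5-yn-2-yl}oxy)oxane F5; n-BuLi (2.2 equiv, THF, −78 °C) then converts F5 by elimination and chlorine–lithium exchange into lithium alkynyl ether 12, where the route is rejoined and protonation gives 13.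

Step 3. Under the basic ring closure the epoxide may migrate towards the tertiary alkoxide (Payne rearrangement), and the small, water-miscible epoxy alcohol may be lost on concentration. The fallback never passes through the free hydroxy-epoxide. It sets out from monotosylate 4, isolated for this purpose: Ac2O, pyridine, 0 °C acylates only the secondary hydroxyl to give (2S)-3-hydroxy-3-methyl-1-[(4-methylbenzenesulfonyl)oxy]butan-2-yl acetate F6; 3,4-dihydro-2H-pyran with PPTS then protects the tertiary hydroxyl to give (2S)-3-methyl-1-[(4-methylbenzenesulfonyl)oxy]-3-(oxan-2-yloxy)butan-2-yl acetate F7; K2CO3 in MeOH cleaves the acetate and the liberated secondary alkoxide closes the epoxide, which comes back to the route at 6.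

Further compounds
F1 | step 10 | 2-(5-methylhex-4-en-1-yn-1-yl)-2,3-dihydro-1H-naphtho[1,8-de][1,3,2]diazaborinine | CC(C)=CCC#CB1Nc2cccc3cccc(N1)c23
F2 | step 10 | 2-[(2S)-5-(3-methylbut-2-en-1-yl)-2-[2-(oxan-2-yloxy)propan-2-yl]-4-[(Z)-2-phenylethenyl]-2,3-dihydro-1-benzofuran-6-yl]-2,3-dihydro-1H-naphtho[1,8-de][1,3,2]diazaborinine, both acetal epimers | CC(C)=CCc1c(B3Nc4cccc5cccc(N3)c45)cc2c(c1/C=C\c1ccccc1)C[C@@H](C(C)(C)OC1CCCCO1)O2
F3 | step 10 | [(2S)-2-(2-hydroxypropan-2-yl)-5-(3-methylbut-2-en-1-yl)-4-[(Z)-2-phenylethenyl]-2,3-dihydro-1-benzofuran-6-yl]boronic acid | CC(C)=CCc1c(B(O)O)cc2c(c1/C=C\c1ccccc1)C[C@@H](C(C)(C)O)O2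
F4 | step 7 | (3S,7Z)-2-methyl-2-(oxan-2-yloxy)-8-phenyloct-7-en-5-yn-3-yl formate, both acetal epimers | CC(C)(OC1CCCCO1)[C@@H](OC=O)CC#C/C=C\c1ccccc1
F5 | step 7 | 2-({(3S,7Z)-3-[(2,2-dichloroethenyl)oxy]-2-methyl-8-phenyloct-7-en-5-yn-2-yl}oxy)oxane, both acetal epimers | CC(C)(OC1CCCCO1)[C@@H](OC=C(Cl)Cl)CC#C/C=C\c1ccccc1
F6 | step 3 | (2S)-3-hydroxy-3-methyl-1-[(4-methylbenzenesulfonyl)oxy]butan-2-yl acetate | CC(C)(O)[C@@H](OC(C)=O)COS(=O)(=O)c1ccc(C)cc1
F7 | step 3 | (2S)-3-methyl-1-[(4-methylbenzenesulfonyl)oxy]-3-(oxan-2-yloxy)butan-2-yl acetate, both acetal epimers | CC(C)(OC1CCCCO1)[C@@H](OC(C)=O)COS(=O)(=O)c1ccc(C)cc1
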